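The constants were chosen freely.

The slowness of epsilon, whose X meets Z more slowly than X.Z goes on to D, lies in a meeting that can undo itself, so you reckon what is left of X, not what is made.

    X + Z ⇌ X.Z (K1 = 97.6 M⁻¹, k1 = 6.91 M⁻¹ min⁻¹)
    X.Z → D (k2 = 0.124 min⁻¹)

in all of them: X 10 mM; time 80 min

|  | Z |
|---|---|
| epsilon | 10.0 mM |
| gamma | 20.0 mM |
| zeta | 40.0 mM |
| beta | 80.0 mM |

* amount of D at the end, in percent of the X charged for epsilon, gamma, zeta, beta, in this order
* how the row runs (falls all the way / rises all the way / hardly changes / rises, then falls / falls, then rises)

- "hardly changes" means that all values lie within two and a half points (for a concentration: within two and a half percent of the largest)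
- run time (epsilon): 80 min

Start with epsilon, where the charges are equal. X.Z falls back at 0.0708 min⁻¹, which is slower than it goes on to D at 0.124 min⁻¹, so a share of 63.7 % of every meeting ends in D. X.Z lives about 5.13 min, far shorter than the run, so you may treat the two steps as one. Its constant is the first-step rate constant times that share, the capture constant 4.40 M⁻¹ min⁻¹. With equal charges, the fraction left is one over one plus constant times charge times time, which gives 22.1 %.

The weak link is that this count treats the whole of what is left as free X, whereas a slice waits as X.Z and meets nothing. That slice, relative to free X, is the first-step forward rate over the loss rate of X.Z. Read at half the Z charge, as a round figure of my own, it is 0.177. Dividing the capture constant by one plus the slice gives 3.74 M⁻¹ min⁻¹, so 25.1 % is left and D in epsilon is 74.9 %.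

The forecast, holding that “about 64% of it goes forward”, gave 74.5 %, 95.8 %, 99.8 % and 100 %, a row that rises all the way. The simulation gives 74.5 %, 96.4 %, 99.8 % and 100 %, a row that rises all the way.

In epsilon the shortfall of D comes from the return of X.Z to X + Z and the length of the run acting together: against 74.5 %, a one-way first step gives 83.1 % and a run ten times as long gives 97.1 %. The wearing away of Z is a part of it too, for Z held at its charge in epsilon gives D 94.2 %. With the slice read at that [Z], the capture constant becomes 3.25 M⁻¹ min⁻¹, and this pseudo-first-order decay leaves 7.45 % against the run's 5.80 %. Gamma has twice the Z, and half its charge is that same [Z]. In gamma, constant times excess Z times time is 2.60, and the unequal-charge law then leaves 3.86 % against the run's 3.60 %.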